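Count the gap.

| flask | solid substrate | remark | time |
|---|---|---|---|
| summer | 0.013 M | run made earlier |  |
| noon | 0.030 M | run made earlier |  |
| flask | 0.020 M |  | 10 min |

- summer (time / min: solid substrate / %, over-reaction product / %, target / %): 1.00: 0.9, 74.7, 6.9; 3.00: 0, 100.2, 0.1; 5.00: 0, 99.6, 0; 8.00: 0, 99.7, 0.8
- noon (time / min: solid substrate / %, over-reaction product / %, target / %): 2.00: 0.3, 95.2, 1.1; 4.00: 0, 100.4, 0; 6.00: 0, 99.9, 0.2; 8.00: 0.3, 100.6, 0.7

(each reading ± 0.5 percentage points)

1. the state of affairs at 10 min: stopped, and by what, or still going (for what has run out or reacted, a solid counts together with what of it has only dissolved) (it is still moving / all of the solid substrate has reacted / forward and back rates have come level)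
2. part of the solid substrate that has turned into other species by 10 min (what has only dissolved does not count)
3. the over-reaction product standing at 10 min, as a percentage of the solid substrate charged

- solid, in amounts per volume of the solution: solid substrate
- the analysis behind the earlier runs scatters by 0.5 percentage points, standard deviation
- on the list of suspects stand: starting material <-> intermediate A; starting material -> intermediate B; starting material <-> intermediate C; intermediate B -> target; target -> over-reaction product; solid substrate <-> starting material
- at the start none of the solid substrate is in solution
- what has only dissolved of solid substrate counts as not reacted
- the reaction counts as stopped when no species that holds the solid substrate changes by six tenths of a point or more over the second half of the time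

On the list of suspects, a molecule of starting material that enters intermediate A or intermediate C can come back, while the way through intermediate B runs forward to target and on to over-reaction product. At each fork the molecule either returns or moves towards that end, so the open question is time. Time is measured by the gap, the share of the charge not yet over-reaction product: 25.3% in the summer run at 1.00 min, 4.80% in the noon run at 2.00 min. Read across these two charges, the readings give 0.417 min, the gap half-life, the time in which the gap halves.

The flask, at c(solid substrate) = 0.020 M, looks nearly like the noon run at 0.030 M, which reads 100.6% at 8.00 min, with a scatter of 0.5 percentage points. The flask should end full because 19.2 halvings fit between 2.00 min and 10 min. The reckoning here, starting the flask from the noon gap, leaves <0.001%, so >99.9% over-reaction product. The noon solid reads 0% at 4.00 min.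

The forecast gives all of the solid substrate has reacted, 100% converted and 99.8% over-reaction product, holding that “Loading barely changes the timescale”. Its product figure is 99.8%, the reckoning here >99.9%.

The flask gives all of the solid substrate has reacted, with 100% converted and 100% over-reaction product. That product stood at 74.9% after 1.00 min and came within 5 points of its end value at 1.93 min. From the 1.00 min value, the gap half-life puts that mark at 1.97 min, and 10 min stands far beyond it.

    starting material ⇌ intermediate A (K = 0.510, k = 0.110 s⁻¹)
    starting material → intermediate B (k = 0.0680 s⁻¹)
    starting material ⇌ intermediate C (K = 0.590, k = 0.0760 s⁻¹)
    intermediate B → target (k = 0.260 s⁻¹)
    target → over-reaction product (k = 0.0980 s⁻¹)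
    solid substrate ⇌ starting material, rate k6*(cs6 - [starting material]) while solid is left; crystals form when [starting material] > cs6 (solubility = 19.0 mM, k = 1.90 s⁻¹)

A neighbour charged with 0.034 M has the same 10 min. Taking the noon gap as its own at 2.00 min, 19.2 halvings of 0.417 min leave <0.001%. Computed, that neighbour holds 100% over-reaction product, with 0% of its solid substrate left.

All runs were generated by integration for substances that don't exist; noise was put on by code.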